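**Plan**

- Retrosynthesis (chromene numbering O1, C2, C3, C4, C4a, C5–C8, C8a): the two N-tosyl groups come off last; the pyran ring is cut at O1–C2 and C4–C4a back to a hydroquinone and 3-methylbut-2-enal; the hydroquinone goes back through a para-quinone to a 1-ethoxy-3,4-dimethoxybenzene; that benzene ring is cut at C5–C4a and C8–C8a.
- Feature used: on the benzene ring the indol-3-yl carbons C5 and C8 are para and enclose the neighbouring oxygen-bearing carbons C6 and C7, while C4a/C8a is a C–H/C–O pair; this is a 2,5-di(indolyl)-3,4-dimethoxycyclopentadienone in which an ynol ether takes the place of the carbonyl bridge.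
- Forward order: indolylacetate → 1,3-di(indolyl)acetone (Claisen, decarboxylation) → cyclopentane ring (double Claisen with dimethyl oxalate) → dienone (two O-methylations) → benzene ring (Diels–Alder, loss of CO) → quinone → hydroquinone → pyran ring → free indoles.
- Oxygen pattern: C6–OMe/C8a–OEt is the only para-dialkoxy pair, so oxidation frees exactly O6 and O8a and keeps the C7 methoxyl; only O8a has a free ortho carbon (C4a), which fixes where the pyran ring forms.
- Stereochemistry: the target has no stereocentre and no stereogenic double bond; the transient centres (C5 of the cyclopentenediones, the bridgeheads of the cycloadduct) are erased.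

Key step: step 6

Remark: methyl indol-3-ylacetate (the methyl ester of indole-3-acetic acid), dimethyl oxalate, ethoxyacetylene (as a solution in hexanes) and 3-methylbut-2-enal are taken as purchased; Ts = 4-methylbenzenesulfonyl.

**Route**

Step 1
Reactants: 1 methyl indol-3-ylacetate
Product: 2 methyl (1-tosylindol-3-yl)acetate
Conditions: NaH (1.1 equiv), DMF, 0 °C; TsCl, 0 °C → rt
Reagents that add atoms: p-toluenesulfonyl chloride, Cc1ccc(S(=O)(=O)Cl)cc1
Why: N-sulfonylation of the indolide anion, the fastest-formed anion of 1, installs an electron-withdrawing group that should shield both indoles from the oxidant and the electrophiles used later.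

Step 2
Reactants: 2 methyl (1-tosylindol-3-yl)acetate (two molecules)
Product: 4 1,3-bis(1-tosylindol-3-yl)propan-2-one, via β-keto ester 3 (not isolated)
Conditions: KOt-Bu (0.6 equiv), THF, 0 °C → rt; then solvent exchange, AcOH–6 M HCl, 100 °C
Reagents that add atoms: none
Why: Claisen self-condensation of the arylacetate is pulled forward by deprotonation of β-keto ester 3, and acid hydrolysis with decarboxylation of the β-keto acid should give the symmetric ketone, the N-sulfonyl groups being stable to acid.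

Step 3
Reactants: 4 1,3-bis(1-tosylindol-3-yl)propan-2-one; 5 dimethyl oxalate
Product: 6 2-hydroxy-3,5-bis(1-tosylindol-3-yl)cyclopent-2-ene-1,4-dione (enol form of the cyclopentane-1,2,4-trione)
Conditions: KOt-Bu (2.2 equiv) added to 4 and 5, THF, 0 °C → rt; then 1 M HCl
Reagents that add atoms: none
Why: Twofold Claisen acylation of the two α-carbons of the ketone by the oxalate, the second one intramolecular (Dieckmann type), closes the five-membered ring as in the classical dibenzyl ketone–oxalate condensation and is driven by the acidity of the product.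

Step 4
Reactants: 6 2-hydroxy-3,5-bis(1-tosylindol-3-yl)cyclopent-2-ene-1,4-dione
Product: 7 2-methoxy-3,5-bis(1-tosylindol-3-yl)cyclopent-2-ene-1,4-dione
Conditions: MeOH, HC(OMe)3 (1.5 equiv), TsOH·H2O (cat.), 50 °C
Reagents that add atoms: methanol, CO
Why: Acid-catalysed enol etherification of a vinylogous acid under equilibrating conditions (the orthoformate removes the water) should place the ether on the oxalate-derived oxygen at C2, because this isomer keeps a cross-conjugated ene-1,4-dione whereas etherification at the C4 oxygen would leave a vicinal dione.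

Step 5
Reactants: 7 2-methoxy-3,5-bis(1-tosylindol-3-yl)cyclopent-2-ene-1,4-dione
Product: 8 3,4-dimethoxy-2,5-bis(1-tosylindol-3-yl)cyclopenta-2,4-dien-1-one
Conditions: K2CO3, Me2SO4, acetone, 40 °C
Reagents that add atoms: dimethyl sulfate, COS(=O)(=O)OC
Why: Enolate O-alkylation: the C5–H of 7 lies between two carbonyls, and its enolate should take the hard sulfate methyl at O1, the oxygen of the ketone-type carbonyl, while the C4 carbonyl, a vinylogous ester that behaves like the ester group of a β-keto ester enolate, stays as C=O, which gives the symmetric push–pull dienone and erases the C5 centre.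

Step 6
Reactants: 8 3,4-dimethoxy-2,5-bis(1-tosylindol-3-yl)cyclopenta-2,4-dien-1-one; 9 ethoxyacetylene
Product: 11 1-ethoxy-3,4-dimethoxy-2,5-bis(1-tosylindol-3-yl)benzene, via norbornadienone adduct 10 (not isolated)
Conditions: 9 (10 equiv, solution in hexanes), toluene, sealed tube, 90 °C, argon
Reagents that add atoms: none
Why: Dienone 8 acts as the 4π component through C2–C5 and the polarised, electron-rich triple bond of 9 as the 2π component in a concerted [4+2] cycloaddition that forms C5–C4a and C8–C8a and gives the 7-oxonorbornadiene 10. This bridged ketone should lose CO at once by cheletropic extrusion, the closest known reaction type being the benzannulation of tetraarylcyclopentadienones with alkynes. The only ring closed is the central benzene ring, made by intermolecular [4+2] annulation and aromatised by the extrusion. No stereocentre is created in the product, since the two bridgehead centres of 10 vanish when CO leaves. Regiochemistry is not at stake, because 8 has a mirror plane through C1 and the midpoint of C3–C4 and either orientation of 9 gives the same arene. What the step needs is cycloaddition faster than dimerisation of 8 and faster than thermal decay of 9 to ketene; the bulky 2,5-indolyl groups and the push–pull methoxy groups of 8 should slow dimerisation, and an excess of 9 at about 90 °C should favour the cross reaction.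

Step 7
Reactants: 11 1-ethoxy-3,4-dimethoxy-2,5-bis(1-tosylindol-3-yl)benzene
Product: 12 3-methoxy-2,5-bis(1-tosylindol-3-yl)cyclohexa-2,5-diene-1,4-dione
Conditions: (NH4)2Ce(NO3)6 (2.5 equiv), MeCN–H2O, 0 °C
Reagents that add atoms: water, O
Why: Oxidative dealkylation of a para-dialkoxybenzene by tetravalent cerium should act on the only para-dialkoxy pair (C6–OMe/C8a–OEt), giving the para-quinone with loss of methanol and ethanol while the C7 methoxyl survives as a vinylogous ester and the electron-poor N-sulfonyl indoles are not oxidised.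

Step 8
Reactants: 12 3-methoxy-2,5-bis(1-tosylindol-3-yl)cyclohexa-2,5-diene-1,4-dione
Product: 13 3-methoxy-2,5-bis(1-tosylindol-3-yl)benzene-1,4-diol
Conditions: Na2S2O4, THF–H2O, rt, argon; crude product used at once
Reagents that add atoms: none
Why: Two-electron reduction of a quinone to its hydroquinone by dithionite is standard and touches neither the sulfonamides nor the methyl ether.

Step 9
Reactants: 13 3-methoxy-2,5-bis(1-tosylindol-3-yl)benzene-1,4-diol; 14 3-methylbut-2-enal
Product: 17 N,N'-ditosyl kumbicin C (7-methoxy-2,2-dimethyl-5,8-bis(1-tosylindol-3-yl)-2H-chromen-6-ol), via benzodioxaborin 15 (not isolated), via ortho-quinone methide 16 (not isolated)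
Conditions: PhB(OH)2 (1 equiv), AcOH (cat.), toluene, reflux (Dean–Stark), argon
Reagents that add atoms: none
Why: Phenylboronic acid-templated ortho-specific condensation of a phenol with an enal should deliver the aldehyde carbon to C4a, the only free ring carbon and ortho to O8a alone; the dioxaborin 15 then fragments to the ortho-quinone methide 16, whose oxa-6π electrocyclisation closes the pyran ring.

Step 10
Reactants: 17 N,N'-ditosyl kumbicin C
Product: 18 kumbicin C
Conditions: Mg turnings (excess), MeOH–THF, rt, sonication, argon; aq. NH4Cl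
Reagents that add atoms: none
Why: Electron transfer from magnesium in methanol cleaves the N–S bonds of N-arylsulfonyl indoles, and this reducing, non-alkylating medium should spare the oxidisable para-alkoxyphenol and the chromene double bond.

**Compound list**

1 | methyl indol-3-ylacetate | COC(=O)Cc1c[nH]c2ccccc12 | starting material
2 | methyl (1-tosylindol-3-yl)acetate | COC(=O)Cc1cn(S(=O)(=O)c2ccc(C)cc2)c2ccccc12 | intermediate
3 | methyl 3-oxo-2,4-bis(1-tosylindol-3-yl)butanoate (racemic, formed in the flask) | COC(=O)C(c1cn(S(=O)(=O)c2ccc(C)cc2)c2ccccc12)C(=O)Cc1cn(S(=O)(=O)c2ccc(C)cc2)c2ccccc12 | intermediate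
4 | 1,3-bis(1-tosylindol-3-yl)propan-2-one | O=C(Cc1cn(S(=O)(=O)c2ccc(C)cc2)c2ccccc12)Cc1cn(S(=O)(=O)c2ccc(C)cc2)c2ccccc12 | intermediate
5 | dimethyl oxalate | COC(=O)C(=O)OC | starting material
6 | 2-hydroxy-3,5-bis(1-tosylindol-3-yl)cyclopent-2-ene-1,4-dione (racemic, C5 labile) | O=C1C(c2cn(S(=O)(=O)c3ccc(C)cc3)c3ccccc23)C(=O)C(O)=C1c1cn(S(=O)(=O)c2ccc(C)cc2)c2ccccc12 | intermediate
7 | 2-methoxy-3,5-bis(1-tosylindol-3-yl)cyclopent-2-ene-1,4-dione (racemic, C5 labile) | O=C1C(c2cn(S(=O)(=O)c3ccc(C)cc3)c3ccccc23)C(=O)C(OC)=C1c1cn(S(=O)(=O)c2ccc(C)cc2)c2ccccc12 | intermediate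
8 | 3,4-dimethoxy-2,5-bis(1-tosylindol-3-yl)cyclopenta-2,4-dien-1-one | O=C1C(c2cn(S(=O)(=O)c3ccc(C)cc3)c3ccccc23)=C(OC)C(OC)=C1c1cn(S(=O)(=O)c2ccc(C)cc2)c2ccccc12 | intermediate
9 | ethoxyacetylene | C#COCC | starting material
10 | 2-ethoxy-5,6-dimethoxy-1,4-bis(1-tosylindol-3-yl)bicyclo[2.2.1]hepta-2,5-dien-7-one (racemic, formed in the flask) | O=C1C2(c3cn(S(=O)(=O)c4ccc(C)cc4)c4ccccc34)C(OCC)=CC1(c1cn(S(=O)(=O)c3ccc(C)cc3)c3ccccc13)C(OC)=C2OC | intermediate
11 | 1-ethoxy-3,4-dimethoxy-2,5-bis(1-tosylindol-3-yl)benzene | CCOc1cc(-c2cn(S(=O)(=O)c3ccc(C)cc3)c3ccccc23)c(OC)c(OC)c1-c1cn(S(=O)(=O)c2ccc(C)cc2)c2ccccc12 | intermediate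
12 | 3-methoxy-2,5-bis(1-tosylindol-3-yl)cyclohexa-2,5-diene-1,4-dione | O=C1C=C(c2cn(S(=O)(=O)c3ccc(C)cc3)c3ccccc23)C(=O)C(OC)=C1c1cn(S(=O)(=O)c2ccc(C)cc2)c2ccccc12 | intermediate
13 | 3-methoxy-2,5-bis(1-tosylindol-3-yl)benzene-1,4-diol | Oc1cc(-c2cn(S(=O)(=O)c3ccc(C)cc3)c3ccccc23)c(O)c(OC)c1-c1cn(S(=O)(=O)c2ccc(C)cc2)c2ccccc12 | intermediate
14 | 3-methylbut-2-enal | CC(C)=CC=O | starting material
15 | 7-methoxy-4-(2-methylprop-1-en-1-yl)-2-phenyl-5,8-bis(1-tosylindol-3-yl)-4H-1,3,2-benzodioxaborin-6-ol (racemic, formed in the flask) | CC(C)=CC1OB(c2ccccc2)Oc2c(-c3cn(S(=O)(=O)c4ccc(C)cc4)c4ccccc34)c(OC)c(O)c(-c3cn(S(=O)(=O)c4ccc(C)cc4)c4ccccc34)c21 | intermediate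
16 | (Z)-4-hydroxy-3-methoxy-6-(3-methylbut-2-en-1-ylidene)-2,5-bis(1-tosylindol-3-yl)cyclohexa-2,4-dien-1-one (formed in the flask) | CC(C)=C/C=C1\C(=O)C(c2cn(S(=O)(=O)c3ccc(C)cc3)c3ccccc23)=C(OC)C(O)=C1c1cn(S(=O)(=O)c2ccc(C)cc2)c2ccccc12 | intermediate
17 | N,N'-ditosyl kumbicin C, 7-methoxy-2,2-dimethyl-5,8-bis(1-tosylindol-3-yl)-2H-chromen-6-ol | COc1c(O)c(-c2cn(S(=O)(=O)c3ccc(C)cc3)c3ccccc23)c2c(c1-c1cn(S(=O)(=O)c3ccc(C)cc3)c3ccccc13)OC(C)(C)C=C2 | intermediate
18 | kumbicin C, 5,8-di(1H-indol-3-yl)-7-methoxy-2,2-dimethyl-2H-chromen-6-ol | COc1c(O)c(-c2c[nH]c3ccccc23)c2c(c1-c1c[nH]c3ccccc13)OC(C)(C)C=C2 | target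

**Step count and risks**

Total step count: 10. Longest linear sequence: 10 steps (1 → 18).

Steps most likely to fail:

Step 5. The enolate of 7 may be methylated at carbon C5 or at the C4 oxygen instead of O1, and the dienone may dimerise while it is isolated. The fallback leaves the route at 6 and rejoins it at 12.
- The two adjacent enol oxygens of 6 are bridged with t-Bu2Si(OTf)2 and 2,6-lutidine in CH2Cl2 to give the silylene-bridged dienone 2,2-di-tert-butyl-4,6-bis(1-tosylindol-3-yl)cyclopenta[d][1,3,2]dioxasilol-5-one F1. One silicon atom can span only neighbouring oxygens and silylation does not go to carbon, so only the 3,4-dioxygenated dienone can form.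
- F1 and ethoxyacetylene 9 (toluene, 90 °C) should pass through the bridged 7-oxonorbornadiene adduct F2, lose CO and give the benzodioxasilole 2,2-di-tert-butyl-5-ethoxy-4,7-bis(1-tosylindol-3-yl)benzo[d][1,3,2]dioxasilole F3.
- (NH4)2Ce(NO3)6 in aqueous MeCN should oxidise the para O6/OEt pair with hydrolytic loss of the silicon bridge (aqueous HF in MeCN if needed), leaving the hydroxyquinone 3-hydroxy-2,5-bis(1-tosylindol-3-yl)cyclohexa-2,5-diene-1,4-dione F4.
- Acid-catalysed etherification of this vinylogous acid (MeOH, H2SO4 cat.) gives 12.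

Step 6. The cycloaddition may be too slow at the temperature that ethoxyacetylene tolerates (on stronger heating it fragments to ketene and ethene), so that dimerisation of the dienone or decay of the alkyne wins. The fallback runs from 8 back to 11.
- 1,1-Diethoxyethene (ketene diethyl acetal) is a more nucleophilic, heat-stable two-carbon partner of the same oxidation level; it is heated with 8 in xylene at 130 °C.
- The [4+2] adduct 5,5-diethoxy-2,3-dimethoxy-1,4-bis(1-tosylindol-3-yl)bicyclo[2.2.1]hept-2-en-7-one F5 should lose CO to the ketal 5,5-diethoxy-2,3-dimethoxy-1,4-bis(1-tosylindol-3-yl)cyclohexa-1,3-diene F6.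
- F6 eliminates ethanol (TsOH cat.) to give 11 with the same two new C–C bonds.

Step 9. Bond formation at C4a, crowded by the indolyl group at C5, may lag behind air oxidation of the hydroquinone or self-condensation of the aldehyde. The fallback runs from 13 back to 17.
- O-Alkylation of the less hindered O8a–H with 3-chloro-3-methylbut-1-yne (K2CO3, KI, acetone) gives the propargyl ether 2-methoxy-4-[(2-methylbut-3-yn-2-yl)oxy]-3,6-bis(1-tosylindol-3-yl)phenol F7.
- Heating in N,N-diethylaniline (180 °C) should bring about aromatic Claisen rearrangement to C4a and enolisation to the allenylphenol 3-methoxy-6-(3-methylbuta-1,2-dien-1-yl)-2,5-bis(1-tosylindol-3-yl)benzene-1,4-diol F8.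
- A 1,5-hydrogen shift leads to the ortho-quinone methide 16 of the main route, and 6π electrocyclisation gives 17.

Further compounds
F1 | step 5 | 2,2-di-tert-butyl-4,6-bis(1-tosylindol-3-yl)-5H-cyclopenta[d][1,3,2]dioxasilol-5-one | O=C1C(c2cn(S(=O)(=O)c3ccc(C)cc3)c3ccccc23)=C2O[Si](C(C)(C)C)(C(C)(C)C)OC2=C1c1cn(S(=O)(=O)c2ccc(C)cc2)c2ccccc12
F2 | step 5 | 7-oxonorbornadiene adduct of F1 and ethoxyacetylene (racemic) | O=C1C2(c3cn(S(=O)(=O)c4ccc(C)cc4)c4ccccc34)C(OCC)=CC1(c1cn(S(=O)(=O)c3ccc(C)cc3)c3ccccc13)C1=C2O[Si](C(C)(C)C)(C(C)(C)C)O1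
F3 | step 5 | 2,2-di-tert-butyl-5-ethoxy-4,7-bis(1-tosylindol-3-yl)benzo[d][1,3,2]dioxasilole | CCOc1cc(-c2cn(S(=O)(=O)c3ccc(C)cc3)c3ccccc23)c2O[Si](C(C)(C)C)(C(C)(C)C)Oc2c1-c1cn(S(=O)(=O)c2ccc(C)cc2)c2ccccc12
F4 | step 5 | 3-hydroxy-2,5-bis(1-tosylindol-3-yl)cyclohexa-2,5-diene-1,4-dione | O=C1C=C(c2cn(S(=O)(=O)c3ccc(C)cc3)c3ccccc23)C(=O)C(O)=C1c1cn(S(=O)(=O)c2ccc(C)cc2)c2ccccc12
F5 | step 6 | 5,5-diethoxy-2,3-dimethoxy-1,4-bis(1-tosylindol-3-yl)bicyclo[2.2.1]hept-2-en-7-one (racemic) | O=C1C2(c3cn(S(=O)(=O)c4ccc(C)cc4)c4ccccc34)C(OCC)(OCC)CC1(c1cn(S(=O)(=O)c3ccc(C)cc3)c3ccccc13)C(OC)=C2OC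
F6 | step 6 | 5,5-diethoxy-2,3-dimethoxy-1,4-bis(1-tosylindol-3-yl)cyclohexa-1,3-diene | CCOC1(OCC)CC(c2cn(S(=O)(=O)c3ccc(C)cc3)c3ccccc23)=C(OC)C(OC)=C1c1cn(S(=O)(=O)c2ccc(C)cc2)c2ccccc12
F7 | step 9 | 2-methoxy-4-[(2-methylbut-3-yn-2-yl)oxy]-3,6-bis(1-tosylindol-3-yl)phenol | C#CC(C)(C)Oc1cc(-c2cn(S(=O)(=O)c3ccc(C)cc3)c3ccccc23)c(O)c(OC)c1-c1cn(S(=O)(=O)c2ccc(C)cc2)c2ccccc12
F8 | step 9 | 3-methoxy-6-(3-methylbuta-1,2-dien-1-yl)-2,5-bis(1-tosylindol-3-yl)benzene-1,4-diol | CC(C)=C=Cc1c(O)c(-c2cn(S(=O)(=O)c3ccc(C)cc3)c3ccccc23)c(OC)c(O)c1-c1cn(S(=O)(=O)c2ccc(C)cc2)c2ccccc12
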